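The seven-membered ring (C1, C5–C10; daucane numbering) is disconnected into a four-carbon diene C1=C5–C6=C7, carried by a 2-methyl-1-vinylcyclopentene that already holds the five-membered ring with C2–O and C4(OH)(isopropyl), and a three-carbon unit C8–C9–C10, a rhodium vinylcarbenoid with oxygen on C10. In one operation, catalyst-controlled cyclopropanation of the vinyl group and boat Cope rearrangement of the cis-divinylcyclopropane (a formal (4+3) cycloaddition) form C7–C8 and C1–C10, set the quaternary C1 and C10, and leave C5=C6 and C8=C9 where the C6 ester and the C8–C9 epoxide belong. The feature exploited is this cyclohepta-1,4-diene pattern flanking the quaternary C1.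

Key step: step 7

Remark (numbering): C1 is the quaternary ring-fusion carbon bearing methyl C15; C2 (OAc), C3 (CH2), C4 (C–OH bearing the isopropyl group) and C5 (ring-fusion CH) complete the five-membered ring; C6 (O-angeloyl), C7 (CH2), C8 (epoxide carbon bearing methyl C14), C9 (epoxide CH) and C10 (OAc) complete the seven-membered ring; beta is the face of C15, alpha the opposite face.

Remark (assumption): the sense of induction of Rh2(DOSP)4 is taken to follow its known (1R,2S) preference with the S catalyst in cyclopropanation of monosubstituted alkenes, which is why the S catalyst is chosen in step 7.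

Step 1
Reactants: 1 3-methylbutan-2-one; 2 methacrolein
Product: 3 (S)-5-hydroxy-2,6-dimethylhept-6-en-3-one
Conditions: (+)-Ipc2BCl, Et3N, Et2O, −78 °C; then 2, −78 → −20 °C; H2O2, MeOH, pH 7 buffer
Reagents that add atoms: none
Why: Boron aldol reaction of the methyl-side diisopinocampheyl enol borinate through a cyclic transition state; the ligand derived from (−)-alpha-pinene should direct attack to the si face of methacrolein, which sets the carbinol carbon (later C2) as S.

Step 2
Reactants: 3 (S)-5-hydroxy-2,6-dimethylhept-6-en-3-one; 4 ethynylmagnesium bromide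
Product: 5 (3R,5S)-6-methyl-3-(propan-2-yl)hept-6-en-1-yne-3,5-diol
Conditions: HC≡CMgBr (3.5 equiv), THF–CH2Cl2, −78 → −20 °C; aq NH4Cl
Reagents that add atoms: none
Why: Chelation-controlled (Cram-chelate) Grignard addition to a beta-hydroxy ketone: the bromomagnesium alkoxide formed by the first equivalent holds the ketone in a six-membered chelate with the isopropenyl group equatorial, and external axial attack of the small alkynyl nucleophile should give the 1,3-anti diol (new centre C4 R, its hydroxyl trans to the C2 hydroxyl in the later ring).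

Step 3
Reactants: 5 (3R,5S)-6-methyl-3-(propan-2-yl)hept-6-en-1-yne-3,5-diol
Product: 6 (1R,3S)-5-ethenyl-4-methyl-1-(propan-2-yl)cyclopent-4-ene-1,3-diol
Conditions: second-generation Grubbs catalyst RuCl2(=CHPh)(H2IMes)(PCy3) (5–10 mol%), ethylene (1 atm), toluene, 80 °C
Reagents that add atoms: none
Why: Ring-closing enyne metathesis in the exo mode converts the 1,6-enyne into the 1-vinylcyclopentene with the tetrasubstituted C1=C5 bond, so that C6=C7 appears as the vinyl group; neither stereocentre is touched.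

Step 4
Reactants: 6 (1R,3S)-5-ethenyl-4-methyl-1-(propan-2-yl)cyclopent-4-ene-1,3-diol
Product: 7 (1R,3S)-5-ethenyl-4-methyl-1-(propan-2-yl)-1,3-bis(triethylsilyloxy)cyclopent-4-ene
Conditions: TESOTf (2.5 equiv), 2,6-lutidine, CH2Cl2, −78 → 0 °C
Reagents that add atoms: triethylsilyl trifluoromethanesulfonate, CC[Si](CC)(CC)OS(=O)(=O)C(F)(F)F
Why: A silyl triflate with a hindered base silylates the secondary and the tertiary allylic hydroxyl alike, which removes O–H insertion as a pathway in the carbenoid step; no stereocentre is affected.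

Step 5
Reactants: 8 ethyl diazoacetate; 9 (tert-butyldimethylsilyloxy)acetaldehyde
Product: 10 ethyl 4-(tert-butyldimethylsilyloxy)-2-diazo-3-hydroxybutanoate (racemic)
Conditions: DBU (10 mol%), MeCN, 0 °C → rt
Reagents that add atoms: none
Why: Base-catalysed aldol-type addition of the diazoacetate carbon to the aldehyde gives the beta-hydroxy-alpha-diazo ester; its carbinol centre disappears in the next step.

Step 6
Reactants: 10 ethyl 4-(tert-butyldimethylsilyloxy)-2-diazo-3-hydroxybutanoate
Product: 11 ethyl (E)-4-(tert-butyldimethylsilyloxy)-2-diazobut-3-enoate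
Conditions: POCl3, Et3N, CH2Cl2, −20 → 0 °C; used at once
Reagents that add atoms: none
Why: Dehydration of a beta-hydroxy-alpha-diazo ester with POCl3 and Et3N is the standard entry to vinyldiazoacetates; elimination can only occur toward the silyloxy-bearing carbon and should place the silyloxy group trans to the diazo carbon (E) for steric reasons.

Step 7
Reactants: 7 (1R,3S)-5-ethenyl-4-methyl-1-(propan-2-yl)-1,3-bis(triethylsilyloxy)cyclopent-4-ene; 11 ethyl (E)-4-(tert-butyldimethylsilyloxy)-2-diazobut-3-enoate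
Product: 13 ethyl (1R,2S,4R,10R)-10alpha-(tert-butyldimethylsilyloxy)-2alpha,4beta-bis(triethylsilyloxy)dauca-5,8-dien-14-oate, via cis-divinylcyclopropane 12 (not isolated)
Conditions: Rh2(S-DOSP)4 (dirhodium tetrakis[(S)-N-(4-dodecylbenzenesulfonyl)prolinate], 2 mol%), 11 (2.5 equiv, slow addition), 2,2-dimethylbutane, −40 °C → rt; then toluene, 90 °C
Reagents that add atoms: none
Why: Rh2(S-DOSP)4 turns 11 into a donor/acceptor vinylcarbenoid that cyclopropanates the monosubstituted C6=C7 bond of 7, the carbenoid carbon (C8) bonding to C7 and C6 with the siloxyvinyl group cis to the cyclopentenyl group (12), and heating then drives the Cope rearrangement of this cis-divinylcyclopropane, which cleaves C6–C8 and joins C10 to C1. The closest known reaction type is the rhodium-carbenoid tandem cyclopropanation/Cope rearrangement of vinyldiazoacetates with dienes (formal (4+3) cycloaddition), which is established for 2-methyl-1-vinylcycloalkenes that end as a quaternary methyl-bearing ring-fusion carbon. The three-membered ring is closed by concerted carbenoid addition and the seven-membered ring by the (3,3)-sigmatropic shift through the endo boat, the only geometry open to a cis-divinylcyclopropane, so C5=C6 and C8=C9 are both cis ring alkenes. C1 is controlled by the configuration of C6 in 12 (set by the chiral catalyst, which selects the face of the vinyl group), because from that cyclopropane the boat can deliver C10 only to the alpha face of C1 with the C15 methyl inside; C10 is controlled by the E geometry of the enol ether, which keeps oxygen outside in the boat and hence trans to C15. The step needs chemoselectivity for the vinyl group over the tetrasubstituted C1=C5 bond and over insertion reactions (secured by full silylation and a hydrocarbon solvent), attack at the carbenoid carbon and not at the vinylogous C10 terminus (E-substituted terminus, carboxylate catalyst in a non-polar medium), and catalyst control over the resident C2 and C4 centres.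

Step 8
Reactants: 13 ethyl (1R,2S,4R,10R)-10alpha-(tert-butyldimethylsilyloxy)-2alpha,4beta-bis(triethylsilyloxy)dauca-5,8-dien-14-oate
Product: 14 ethyl (1R,2S,4R,5S,6S,10R)-6alpha-hydroxy-10alpha-(tert-butyldimethylsilyloxy)-2alpha,4beta-bis(triethylsilyloxy)dauc-8-en-14-oate
Conditions: BH3·THF, THF, 0 °C → rt; then 30% H2O2, aq NaOAc, 0 °C → rt
Reagents that add atoms: hydrogen peroxide, OO
Why: Hydroboration–oxidation: borane should add to the electron-neutral trisubstituted C5=C6 bond in preference to the conjugated enoate C8=C9, with boron at the less substituted C6 and syn delivery from the alpha face, anti to the angular C15 methyl and to the allylic C4–O bond (as in hydroboration of steroidal 5-enes), which sets C5 (S) and C6 (S) together.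

Step 9
Reactants: 14 ethyl (1R,2S,4R,5S,6S,10R)-6alpha-hydroxy-10alpha-(tert-butyldimethylsilyloxy)-2alpha,4beta-bis(triethylsilyloxy)dauc-8-en-14-oate
Product: 15 (1R,2S,4R,5S,6S,10R)-10alpha-(tert-butyldimethylsilyloxy)-2alpha,4beta-bis(triethylsilyloxy)dauc-8-ene-6alpha,14-diol
Conditions: DIBAL-H (4 equiv), CH2Cl2, −78 → −20 °C; Rochelle salt
Reagents that add atoms: none
Why: DIBAL-H reduces the conjugated ester in the 1,2 sense to the primary allylic alcohol without touching the silyl ethers or any stereocentre.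

Step 10
Reactants: 15 (1R,2S,4R,5S,6S,10R)-10alpha-(tert-butyldimethylsilyloxy)-2alpha,4beta-bis(triethylsilyloxy)dauc-8-ene-6alpha,14-diol
Product: 17 (1R,2S,4R,5S,6S,10R)-10alpha-(tert-butyldimethylsilyloxy)-2alpha,4beta-bis(triethylsilyloxy)dauc-8-en-6alpha-ol, via allylic mesylate 16 (not isolated)
Conditions: MsCl (1.05 equiv), Et3N, CH2Cl2, −40 °C; then LiBHEt3, THF, −40 → 0 °C
Reagents that add atoms: none
Why: The primary allylic hydroxyl should be mesylated selectively over the hindered secondary C6 hydroxyl at low temperature, and direct (SN2) hydride displacement of the primary allylic mesylate leaves the C14 methyl group on the unmoved C8=C9 bond.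

Step 11
Reactants: 17 (1R,2S,4R,5S,6S,10R)-10alpha-(tert-butyldimethylsilyloxy)-2alpha,4beta-bis(triethylsilyloxy)dauc-8-en-6alpha-ol; 18 angelic acid
Product: 19 (1R,2S,4R,5S,6S,10R)-6alpha-angeloyloxy-10alpha-(tert-butyldimethylsilyloxy)-2alpha,4beta-bis(triethylsilyloxy)dauc-8-ene
Conditions: 18, 2,4,6-trichlorobenzoyl chloride, Et3N, toluene, rt; then 17, toluene, 80 °C
Reagents that add atoms: none
Why: Yamaguchi-type esterification through the mixed 2,4,6-trichlorobenzoic anhydride, run without DMAP, acylates the C6 hydroxyl with retention at C6 and should keep the Z geometry of the angelate.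

Step 12
Reactants: 19 (1R,2S,4R,5S,6S,10R)-6alpha-angeloyloxy-10alpha-(tert-butyldimethylsilyloxy)-2alpha,4beta-bis(triethylsilyloxy)dauc-8-ene
Product: 20 (1R,2S,4R,5S,6S,10R)-6alpha-angeloyloxydauc-8-ene-2alpha,4beta,10alpha-triol
Conditions: HF·pyridine, pyridine, THF, 0 °C → rt
Reagents that add atoms: none
Why: Fluoride-mediated global desilylation under buffered, non-basic conditions should free the C2, C4 and C10 hydroxyls without hydrolysis or migration of the angelate.

Step 13
Reactants: 20 (1R,2S,4R,5S,6S,10R)-6alpha-angeloyloxydauc-8-ene-2alpha,4beta,10alpha-triol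
Product: 21 (1R,2S,4R,5S,6S,8R,9S,10S)-6alpha-angeloyloxy-8alpha,9alpha-epoxydaucane-2alpha,4beta,10alpha-triol
Conditions: VO(acac)2 (5 mol%), t-BuOOH, CH2Cl2, 0 °C → rt
Reagents that add atoms: tert-butyl hydroperoxide, CC(C)(C)OO
Why: Hydroxyl-directed epoxidation: the allylic C10 hydroxyl binds vanadium and delivers oxygen to the same (alpha) face of C8=C9, which sets C8 (R) and C9 (S), while the electron-poor angelate double bond is inert.

Step 14
Reactants: 21 (1R,2S,4R,5S,6S,8R,9S,10S)-6alpha-angeloyloxy-8alpha,9alpha-epoxydaucane-2alpha,4beta,10alpha-triol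
Product: 22 (1R,2S,4R,5S,6S,8R,9S,10S)-2alpha,10alpha-diacetoxy-6alpha-angeloyloxy-8alpha,9alpha-epoxydaucan-4beta-ol (CNP0170993.1)
Conditions: Ac2O, pyridine, DMAP (cat.), CH2Cl2, rt
Reagents that add atoms: acetic anhydride, CC(=O)OC(C)=O
Why: DMAP-catalysed acetylation esterifies the two secondary hydroxyls (C2, C10) and leaves the tertiary C4 hydroxyl free, which completes the target.

Compound list

1 | 3-methylbutan-2-one | CC(C)C(C)=O | starting material
2 | methacrolein (2-methylprop-2-enal) | CC(=C)C=O | starting material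
3 | (S)-5-hydroxy-2,6-dimethylhept-6-en-3-one | C=C(C)[C@@H](O)CC(=O)C(C)C | intermediate
4 | ethynylmagnesium bromide | C#C[Mg]Br | starting material
5 | (3R,5S)-6-methyl-3-(propan-2-yl)hept-6-en-1-yne-3,5-diol | C=C(C)[C@@H](O)C[C@@](O)(C(C)C)C#C | intermediate
6 | (1R,3S)-5-ethenyl-4-methyl-1-(propan-2-yl)cyclopent-4-ene-1,3-diol | C=CC1=C(C)[C@@H](O)C[C@@]1(O)C(C)C | intermediate
7 | (1R,3S)-5-ethenyl-4-methyl-1-(propan-2-yl)-1,3-bis(triethylsilyloxy)cyclopent-4-ene | C=CC1=C(C)[C@@H](O[Si](CC)(CC)CC)C[C@@]1(O[Si](CC)(CC)CC)C(C)C | intermediate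
8 | ethyl diazoacetate | CCOC(=O)C=[N+]=[N-] | starting material
9 | (tert-butyldimethylsilyloxy)acetaldehyde | CC(C)(C)[Si](C)(C)OCC=O | starting material
10 | ethyl 4-(tert-butyldimethylsilyloxy)-2-diazo-3-hydroxybutanoate (racemic) | CCOC(=O)C(=[N+]=[N-])C(O)CO[Si](C)(C)C(C)(C)C | intermediate
11 | ethyl (E)-4-(tert-butyldimethylsilyloxy)-2-diazobut-3-enoate | CCOC(=O)C(=[N+]=[N-])/C=C/O[Si](C)(C)C(C)(C)C | intermediate
12 | ethyl (1R,2S)-1-[(E)-2-(tert-butyldimethylsilyloxy)ethenyl]-2-[(3S,5R)-2-methyl-5-(propan-2-yl)-3,5-bis(triethylsilyloxy)cyclopent-1-en-1-yl]cyclopropane-1-carboxylate (cis-divinylcyclopropane) | CCOC(=O)[C@]1(/C=C/O[Si](C)(C)C(C)(C)C)C[C@H]1C1=C(C)[C@@H](O[Si](CC)(CC)CC)C[C@@]1(O[Si](CC)(CC)CC)C(C)C | intermediate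
13 | ethyl (1R,2S,4R,10R)-10alpha-(tert-butyldimethylsilyloxy)-2alpha,4beta-bis(triethylsilyloxy)dauca-5,8-dien-14-oate | CCOC(=O)C1=C[C@@H](O[Si](C)(C)C(C)(C)C)[C@@]2(C)[C@@H](O[Si](CC)(CC)CC)C[C@@](O[Si](CC)(CC)CC)(C(C)C)C2=CC1 | intermediate
14 | ethyl (1R,2S,4R,5S,6S,10R)-6alpha-hydroxy-10alpha-(tert-butyldimethylsilyloxy)-2alpha,4beta-bis(triethylsilyloxy)dauc-8-en-14-oate | CCOC(=O)C1=C[C@@H](O[Si](C)(C)C(C)(C)C)[C@@]2(C)[C@@H](O[Si](CC)(CC)CC)C[C@@](O[Si](CC)(CC)CC)(C(C)C)[C@@H]2[C@@H](O)C1 | intermediate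
15 | (1R,2S,4R,5S,6S,10R)-10alpha-(tert-butyldimethylsilyloxy)-2alpha,4beta-bis(triethylsilyloxy)dauc-8-ene-6alpha,14-diol | OCC1=C[C@@H](O[Si](C)(C)C(C)(C)C)[C@@]2(C)[C@@H](O[Si](CC)(CC)CC)C[C@@](O[Si](CC)(CC)CC)(C(C)C)[C@@H]2[C@@H](O)C1 | intermediate
16 | 14-methanesulfonate of 15 (allylic mesylate) | CS(=O)(=O)OCC1=C[C@@H](O[Si](C)(C)C(C)(C)C)[C@@]2(C)[C@@H](O[Si](CC)(CC)CC)C[C@@](O[Si](CC)(CC)CC)(C(C)C)[C@@H]2[C@@H](O)C1 | intermediate
17 | (1R,2S,4R,5S,6S,10R)-10alpha-(tert-butyldimethylsilyloxy)-2alpha,4beta-bis(triethylsilyloxy)dauc-8-en-6alpha-ol | CC1=C[C@@H](O[Si](C)(C)C(C)(C)C)[C@@]2(C)[C@@H](O[Si](CC)(CC)CC)C[C@@](O[Si](CC)(CC)CC)(C(C)C)[C@@H]2[C@@H](O)C1 | intermediate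
18 | angelic acid ((Z)-2-methylbut-2-enoic acid) | C/C=C(/C)C(=O)O | starting material
19 | (1R,2S,4R,5S,6S,10R)-6alpha-angeloyloxy-10alpha-(tert-butyldimethylsilyloxy)-2alpha,4beta-bis(triethylsilyloxy)dauc-8-ene | C/C=C(/C)C(=O)O[C@H]1CC(C)=C[C@@H](O[Si](C)(C)C(C)(C)C)[C@@]2(C)[C@@H](O[Si](CC)(CC)CC)C[C@@](O[Si](CC)(CC)CC)(C(C)C)[C@H]12 | intermediate
20 | (1R,2S,4R,5S,6S,10R)-6alpha-angeloyloxydauc-8-ene-2alpha,4beta,10alpha-triol | C/C=C(/C)C(=O)O[C@H]1CC(C)=C[C@@H](O)[C@@]2(C)[C@@H](O)C[C@@](O)(C(C)C)[C@H]12 | intermediate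
21 | (1R,2S,4R,5S,6S,8R,9S,10S)-6alpha-angeloyloxy-8alpha,9alpha-epoxydaucane-2alpha,4beta,10alpha-triol | C/C=C(/C)C(=O)O[C@H]1C[C@@]2(C)O[C@H]2[C@@H](O)[C@@]2(C)[C@@H](O)C[C@@](O)(C(C)C)[C@H]12 | intermediate
22 | (1R,2S,4R,5S,6S,8R,9S,10S)-2alpha,10alpha-diacetoxy-6alpha-angeloyloxy-8alpha,9alpha-epoxydaucan-4beta-ol (CNP0170993.1) | C/C=C(/C)C(=O)O[C@H]1C[C@@]2(C)O[C@H]2[C@@H](OC(C)=O)[C@@]2(C)[C@@H](OC(C)=O)C[C@@](O)(C(C)C)[C@H]12 | target

Total step count: 14. Longest linear sequence: 12 steps (steps 1–4 and 7–14); the carbenoid precursor 11 is made in a two-step side branch (steps 5–6).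

Steps most likely to fail

1. Step 7. What may go wrong: the diene may attack the oxygen-stabilised carbenoid at its vinylogous C10 terminus, or 11 may react with itself through its enol ether, so that cyclopropane 12 does not form cleanly; the Cope rearrangement may also stall because the C15 methyl lies inside the boat. Fallback (sets out from 7, returns at 13): the same tandem cyclopropanation/Cope sequence is run with the established central-siloxy reagent, ethyl 2-diazo-3-(tert-butyldimethylsilyloxy)but-3-enoate F1 (from commercial ethyl 2-diazo-3-oxobutanoate, TBSOTf, Et3N), under Rh2(S-DOSP)4; it still forms C7–C8 and C1–C10 and sets C1 under catalyst control, and should give the C9 silyl enol ether, ethyl 9-(tert-butyldimethylsilyloxy)-2alpha,4beta-bis(triethylsilyloxy)dauca-5,8-dien-14-oate F2. The C10 oxygen is then introduced by enolate chemistry: cleavage of the enol ether (K2CO3, EtOH, 0 °C) to the beta-keto ester F3, gamma-selective hydroxylation of its dianion (NaH, then n-BuLi; 2-(phenylsulfonyl)-3-phenyloxaziridine), expected anti to the C15 methyl, to the 10alpha-hydroxy beta-keto ester F4, silylation (TBSOTf, 2,6-lutidine) to the 10alpha-silyl ether F5, enol triflate formation at C9 (NaH, PhNTf2) to the enol triflate F6, and reduction of the triflate (Pd(OAc)2, PPh3, Bu3N, HCO2H, DMF) to 13.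

2. Step 8. What may go wrong: borane may be delivered to the beta face, because the alpha face carries the C10 and C2 silyloxy groups and the isopropyl group, which would give the cis-fused 5beta-H/6beta-ol; the enoate may also be reduced in competition. Fallback (sets out from 13, returns at 19): the beta-face preference is used instead. Epoxidation of C5=C6 with mCPBA/NaHCO3 (the enoate is inert) should give the 5beta,6beta-epoxide F7. Lewis-acid Meinwald rearrangement (BF3·OEt2, CH2Cl2, −78 °C) opens it at the tertiary C5, and the C6 hydrogen migrates to the alpha face of C5, anti to the departing oxygen, to give the trans-fused C6 ketone F8. DIBAL-H then reduces the ketone (hydride from the open alpha face) and the ester to the 6beta,14-diol F9. Selective mesylation to the allylic mesylate F10 (not isolated) and LiBHEt3 give the 6beta-alcohol F11, and Mitsunobu esterification with angelic acid 18 (PPh3, DIAD) inverts C6 and gives 19.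

3. Step 2. What may go wrong: 1,3-induction may be eroded or reversed (for example by internal delivery from a magnesium ate complex instead of external attack on the chelate), or the magnesium aldolate may undergo retro-aldol cleavage. Fallback (sets out from 2, returns at 5): the roles of the two carbon groups on C4 are exchanged. The same boron aldol reaction of methacrolein 2 with commercial 4-(trimethylsilyl)but-3-yn-2-one gives the ynone aldol, (S)-5-hydroxy-6-methyl-1-(trimethylsilyl)hept-6-en-1-yn-3-one F12. 1,2-Addition of i-PrMgCl/CeCl3 then brings in the isopropyl group, so that the facial preference that made the main step fail now leads to the needed C4 epimer, the silylated enyne diol F13. K2CO3/MeOH removes the alkynyl silyl group to give 5.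

Further compounds

F1 | step 7 | ethyl 2-diazo-3-(tert-butyldimethylsilyloxy)but-3-enoate | C=C(O[Si](C)(C)C(C)(C)C)C(=[N+]=[N-])C(=O)OCC
F2 | step 7 | ethyl (1R,2S,4R)-9-(tert-butyldimethylsilyloxy)-2alpha,4beta-bis(triethylsilyloxy)dauca-5,8-dien-14-oate | CCOC(=O)C1=C(O[Si](C)(C)C(C)(C)C)C[C@@]2(C)[C@@H](O[Si](CC)(CC)CC)C[C@@](O[Si](CC)(CC)CC)(C(C)C)C2=CC1
F3 | step 7 | ethyl 9-oxo-2alpha,4beta-bis(triethylsilyloxy)dauc-5-en-14-oate (beta-keto ester, C8 epimers) | CCOC(=O)C1C(=O)C[C@@]2(C)[C@@H](O[Si](CC)(CC)CC)C[C@@](O[Si](CC)(CC)CC)(C(C)C)C2=CC1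
F4 | step 7 | ethyl 10alpha-hydroxy-9-oxo-2alpha,4beta-bis(triethylsilyloxy)dauc-5-en-14-oate | CCOC(=O)C1C(=O)[C@@H](O)[C@@]2(C)[C@@H](O[Si](CC)(CC)CC)C[C@@](O[Si](CC)(CC)CC)(C(C)C)C2=CC1
F5 | step 7 | ethyl 10alpha-(tert-butyldimethylsilyloxy)-9-oxo-2alpha,4beta-bis(triethylsilyloxy)dauc-5-en-14-oate | CCOC(=O)C1C(=O)[C@@H](O[Si](C)(C)C(C)(C)C)[C@@]2(C)[C@@H](O[Si](CC)(CC)CC)C[C@@](O[Si](CC)(CC)CC)(C(C)C)C2=CC1
F6 | step 7 | ethyl 10alpha-(tert-butyldimethylsilyloxy)-9-(trifluoromethanesulfonyloxy)-2alpha,4beta-bis(triethylsilyloxy)dauca-5,8-dien-14-oate | CCOC(=O)C1=C(OS(=O)(=O)C(F)(F)F)[C@@H](O[Si](C)(C)C(C)(C)C)[C@@]2(C)[C@@H](O[Si](CC)(CC)CC)C[C@@](O[Si](CC)(CC)CC)(C(C)C)C2=CC1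
F7 | step 8 | ethyl 5beta,6beta-epoxy-10alpha-(tert-butyldimethylsilyloxy)-2alpha,4beta-bis(triethylsilyloxy)dauc-8-en-14-oate | CCOC(=O)C1=C[C@@H](O[Si](C)(C)C(C)(C)C)[C@@]2(C)[C@@H](O[Si](CC)(CC)CC)C[C@@](O[Si](CC)(CC)CC)(C(C)C)[C@]23O[C@@H]3C1
F8 | step 8 | ethyl (5R)-6-oxo-10alpha-(tert-butyldimethylsilyloxy)-2alpha,4beta-bis(triethylsilyloxy)dauc-8-en-14-oate (trans-fused ketone) | CCOC(=O)C1=C[C@@H](O[Si](C)(C)C(C)(C)C)[C@@]2(C)[C@@H](O[Si](CC)(CC)CC)C[C@@](O[Si](CC)(CC)CC)(C(C)C)[C@@H]2C(=O)C1
F9 | step 8 | 10alpha-(tert-butyldimethylsilyloxy)-2alpha,4beta-bis(triethylsilyloxy)dauc-8-ene-6beta,14-diol | OCC1=C[C@@H](O[Si](C)(C)C(C)(C)C)[C@@]2(C)[C@@H](O[Si](CC)(CC)CC)C[C@@](O[Si](CC)(CC)CC)(C(C)C)[C@@H]2[C@H](O)C1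
F10 | step 8 | 14-methanesulfonate of F9 | CS(=O)(=O)OCC1=C[C@@H](O[Si](C)(C)C(C)(C)C)[C@@]2(C)[C@@H](O[Si](CC)(CC)CC)C[C@@](O[Si](CC)(CC)CC)(C(C)C)[C@@H]2[C@H](O)C1
F11 | step 8 | 10alpha-(tert-butyldimethylsilyloxy)-2alpha,4beta-bis(triethylsilyloxy)dauc-8-en-6beta-ol | CC1=C[C@@H](O[Si](C)(C)C(C)(C)C)[C@@]2(C)[C@@H](O[Si](CC)(CC)CC)C[C@@](O[Si](CC)(CC)CC)(C(C)C)[C@@H]2[C@H](O)C1
F12 | step 2 | (S)-5-hydroxy-6-methyl-1-(trimethylsilyl)hept-6-en-1-yn-3-one | C=C(C)[C@@H](O)CC(=O)C#C[Si](C)(C)C
F13 | step 2 | (3R,5S)-6-methyl-3-(propan-2-yl)-1-(trimethylsilyl)hept-6-en-1-yne-3,5-diol | C=C(C)[C@@H](O)C[C@@](O)(C(C)C)C#C[Si](C)(C)C
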